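**Retrosynthetic overview**
1. C–C bond, made first: the benzylic CH2–C18 bond, from o-cresol 1 and 1-bromooctadecane 2 through dimetalated cresol 3, giving 2-nonadecylphenol 4.
2. Key bond, made last: the C4–O bond of the quinone, traced back to the para C–H of 4; forward, phenoxyl radical 5 is oxygenated by O2 to target 6.
3. Rings: none is built. The six-membered carbocycle is bought as o-cresol with the C1 oxygen in place and is only oxidised to the quinone at the end.

Assumption: target 6 has no stereocentre and no stereogenic double bond, so "single enantiomer" is read as the one achiral structure drawn; nothing has to be set or resolved.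

**Step 1**
Reactants: 1 o-cresol (2-methylphenol); 2 1-bromooctadecane
Product: 4 2-nonadecylphenol, via dipotassium 2-methanidylphenolate 3 (not isolated)
Conditions: 1 (1.3 equiv), n-BuLi (2.8 equiv), KOtBu (2.8 equiv), heptane, reflux, 3 h; then 2 (1.0 equiv), THF, −78 °C to rt; aq HCl
Reagents that add atoms: none
Why: The n-BuLi/KOtBu superbase removes the O–H and then a lateral benzylic C–H of 1 (lateral metalation), and the benzylic carbanion of 3, far more nucleophilic than its phenoxide oxygen, displaces bromide from primary bromide 2 (SN2 C-alkylation), so CH2 + C18 gives the C19 chain; excess 1 is washed out with base and no stereocentre is formed.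

**Step 2**
Reactants: 4 2-nonadecylphenol
Product: 6 2-nonadecyl-1,4-benzoquinone, via 2-nonadecylphenoxyl radical 5 (not isolated)
Conditions: Co(salen) [Co(C16H14N2O2)] (10 mol %), pyridine (20 mol %), O2 (1 atm), PhCl/DMF 3:1, 525 nm LEDs, 25 °C
Reagents that add atoms: dioxygen, O=O
Why: Proposed new method: light-gated aerobic para-oxygenation of a non-hindered mono-ortho-alkylphenol. Under O2 the catalyst is expected to rest as the trivalent cobalt phenolate (salen)Co–OAr, which for this weakly reducing phenolate cannot regenerate divalent cobalt thermally. Green-light phenolate-to-cobalt charge transfer (LMCT) is therefore used to homolyse the Co–O bond, releasing phenoxyl radical 5 and divalent Co(salen). The latter binds O2 as the persistent, bulky superoxo (salen)Co–OO•, which couples with 5 at the unhindered para carbon and forms the new C–O bond. The catalyst-bound peroxy-dienone still carries H at C4 and collapses in a Kornblum–DeLaMare-type fragmentation to the quinone and (salen)Co–OH, which with 4 gives back the phenolate and water. A low photon flux keeps 5 far below the superoxo concentration, suppressing phenoxyl C–C/C–O dimerisation, and the one-electron path avoids the ortho-quinone methide that two-electron oxidants make from 2-alkylphenols. The closest known reaction type is the thermal Co(salen)/O2 oxidation of 2,6-disubstituted phenols to p-benzoquinones and the Teuber oxidation with ON(SO3K)2; no stereocentre is formed.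

**Compound list**
1 | o-cresol (2-methylphenol) | Cc1ccccc1O | starting material
2 | 1-bromooctadecane | CCCCCCCCCCCCCCCCCCBr | starting material
3 | dipotassium 2-methanidylphenolate (O,C-dimetalated o-cresol, drawn as the dipotassium salt) | [K+].[K+].[CH2-]c1ccccc1[O-] | intermediate
4 | 2-nonadecylphenol | CCCCCCCCCCCCCCCCCCCc1ccccc1O | intermediate
5 | 2-nonadecylphenoxyl radical | CCCCCCCCCCCCCCCCCCCc1ccccc1[O] | intermediate
6 | 2-nonadecyl-1,4-benzoquinone (2-nonadecylcyclohexa-2,5-diene-1,4-dione, achiral) | CCCCCCCCCCCCCCCCCCCC1=CC(=O)C=CC1=O | target

**Totals and risks**
Total step count: 2. Longest linear sequence: 2. The route has only two steps, so both are ranked and there is no third.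

1. Step 2 (the proposed new method) is the most likely to fail. The LMCT homolysis may be inefficient, 5 may dimerise or be attacked at the free ortho carbon, and the quinone may be photolysed if shorter wavelengths are needed. The fallback is known chemistry and moves the para functionalisation to a C–N bond; it sets out from 4 and comes back at 6. Para C-nitrosation of 4 with NaNO2 and aqueous HCl in EtOH/THF at 0 °C gives 4-nitroso-2-nonadecylphenol F3 (tautomer of the quinone monooxime). Na2S2O4 in THF/water reduces it to 4-amino-2-nonadecylphenol F4. FeCl3 in aqueous HCl/THF oxidises F4 to the quinone imine, which hydrolyses in the same pot to 6. This is the classical nitrosophenol, aminophenol, quinone sequence used for thymoquinone.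

2. Step 1 is second. The dimetalation may be incomplete in the heterogeneous heptane slurry, and the strongly basic carbanion may eliminate HBr from 2 instead of alkylating. The fallback reverses the polarity of the C–C bond; it sets out from 2 and comes back at 4. Bromide 2 with Mg in THF gives octadecylmagnesium bromide F1. Adding 2.2 equiv of F1 to salicylaldehyde (O=Cc1ccccc1O) in THF at 0 °C, where the first equivalent only deprotonates the phenol, gives racemic 2-(1-hydroxynonadecyl)phenol F2 after aqueous HCl. Ionic hydrogenation of F2 with Et3SiH and TFA in CH2Cl2 at 0 °C, through the benzylic cation/ortho-quinone methide, removes the benzylic hydroxyl and gives 4.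

**Further compounds**
F1 | step 1 | octadecylmagnesium bromide | CCCCCCCCCCCCCCCCCC[Mg]Br
F2 | step 1 | 2-(1-hydroxynonadecyl)phenol (racemic) | CCCCCCCCCCCCCCCCCCC(O)c1ccccc1O
F3 | step 2 | 4-nitroso-2-nonadecylphenol | CCCCCCCCCCCCCCCCCCCc1cc(N=O)ccc1O
F4 | step 2 | 4-amino-2-nonadecylphenol | CCCCCCCCCCCCCCCCCCCc1cc(N)ccc1O
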